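**Retrosynthetic overview**
1. The C4–C8 interflavan bond is made last. A robinetinidol C4 cation attacks C8 of purchased (−)-EGCG, with both partners unprotected. The cation comes from the flavan-3,4-diol, which is made by hydride reduction of (+)-dihydrorobinetin.
2. The C3–O bond comes from enolate oxygenation of the (2S)-flavanone. It is set trans by relay from C2.
3. The O1–C2 bond is the only ring closure. It is a catalytic enantioselective 6-endo-trig oxa-Michael closure of the open, unactivated 2'-hydroxychalcone. This is the only catalyst-controlled stereocentre, and C3 and C4 follow from it.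
4. The Cα=Cβ bond comes from Claisen–Schmidt condensation of 4'-benzyloxy-2'-hydroxyacetophenone with 3,4,5-tris(benzyloxy)benzaldehyde.
5. Ring order: all aromatic rings and the whole lower unit are purchased. The upper pyran ring is closed first, then oxygenated at C3, reduced at C4 and arylated at C4.

Assumption: the quinidine-series thiourea is taken, by analogy, to give the (2S)-flavanone. This is checked by CD on the flavanone, and the quinine-derived pseudoenantiomer is used instead if the sign is opposite.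

**Step 1**
Reactants: 1 4'-benzyloxy-2'-hydroxyacetophenone; 2 3,4,5-tris(benzyloxy)benzaldehyde
Product: 3 (E)-tetra-O-benzylrobtein (2'-hydroxychalcone)
Conditions: KOH (50% aq, 10 equiv), EtOH–THF, rt, 48 h; then 1 M HCl
Reagents that add atoms: none
Why: This is a Claisen–Schmidt crossed aldol condensation in which only 1 is enolisable, E1cB dehydration gives the conjugated E-enone, and in strong base the product stays open as its chelated phenoxide, so the chalcone rather than racemic flavanone is isolated and no stereocentre is formed.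

**Step 2**
Reactants: 3 (E)-tetra-O-benzylrobtein
Product: 4 (2S)-tetra-O-benzylrobtin (flavanone)
Conditions: 9-amino-9-deoxy-epi-quinidine 3,5-bis(trifluoromethyl)phenylthiourea (10 mol%), toluene, 0 °C, ca. 72 h, stopped at ca. 65% conversion; 1 M HCl wash; recrystallisation (EtOAc–hexane); recovered 3 recycled
Reagents that add atoms: none
Why: Proposed new method: the quinuclidine base deprotonates the chelated 2'-OH while the thiourea N–H pair holds the s-cis enone carbonyl like an oxyanion hole, so the phenoxide closes 6-endo-trig on one face of Cβ and the enolate is protonated inside the ion pair, which sets C2 as (S) in the same way as chalcone isomerase; the closest known reaction type is the cinchona-thiourea-catalysed asymmetric intramolecular oxa-Michael cyclisation of α-ester-activated 2'-hydroxychalcones, and because closure of the unactivated chalcone is reversible the reaction is stopped kinetically and the ee is upgraded by crystallisation.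

**Step 3**
Reactants: 4 (2S)-tetra-O-benzylrobtin
Product: 6 (2R,3R)-tetra-O-benzyldihydrorobinetin, via lithium enolate 5 (not isolated)
Conditions: LDA (1.1 equiv), THF, −78 °C, 20 min; Davis oxaziridine (1.3 equiv), −78 °C, 1 h; AcOH quench at −78 °C
Reagents that add atoms: 2-(phenylsulfonyl)-3-phenyloxaziridine (Davis reagent), O=S(=O)(N1OC1c1ccccc1)c1ccccc1
Why: This is a Davis enolate oxidation in which kinetic deprotonation at −78 °C gives the lithium enolate without E1cB opening of the pyranone, and oxygen is delivered to the face anti to the 2-aryl group, so the new C3 carbinol is trans to C2 [(2R,3R); the C2 descriptor changes only through CIP priorities].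

**Step 4**
Reactants: 6 (2R,3R)-tetra-O-benzyldihydrorobinetin
Product: 7 (+)-(2R,3R)-dihydrorobinetin
Conditions: H2 (1 atm), 10% Pd/C, THF–MeOH 1:1, rt, 4 h; filtered under N2
Reagents that add atoms: none
Why: Catalytic hydrogenolysis of the four aryl benzyl ethers is much faster at 1 atm and rt than attack on the vinylogous-ester-like aryl ketone or the cyclic C2–O bond, and the neutral medium leaves C2 and C3 untouched.

**Step 5**
Reactants: 7 (+)-(2R,3R)-dihydrorobinetin; 8 (−)-epigallocatechin 3-O-gallate (4 equiv)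
Product: 11 robinetinidol-(4α→8)-epigallocatechin 3-O-gallate (target), via leucorobinetinidin 9 (not isolated), via C4 benzylic cation 10 (not isolated)
Conditions: NaBH4 (4 equiv), EtOH, 0 °C, N2, 1 h; then 8, aq HCl to 0.1 M (pH ca. 1), EtOH–H2O, rt, N2, dark, 18 h; EtOAc extraction; Sephadex LH-20 (EtOH), then RP-HPLC
Reagents that add atoms: none
Why: Borohydride reduction (dihydroflavonol-reductase type) gives the flavan-3,4-diol, which in dilute acid ionises to the 7-OH-stabilised C4 cation and is captured in a Friedel–Crafts alkylation by C8 of the phloroglucinol ring of 8, the most nucleophilic carbon present, mainly from the α-face anti to the 3β-OH, which sets C4 as (S) (2,3-trans-3,4-trans), while the minor 4β and C6-linked isomers are removed chromatographically.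

**Compound list**
1 | 1-[4-(benzyloxy)-2-hydroxyphenyl]ethan-1-one | CC(=O)c1ccc(OCc2ccccc2)cc1O | starting material
2 | 3,4,5-tris(benzyloxy)benzaldehyde | O=Cc1cc(OCc2ccccc2)c(OCc2ccccc2)c(OCc2ccccc2)c1 | starting material
3 | (E)-1-[4-(benzyloxy)-2-hydroxyphenyl]-3-[3,4,5-tris(benzyloxy)phenyl]prop-2-en-1-one | O=C(/C=C/c1cc(OCc2ccccc2)c(OCc2ccccc2)c(OCc2ccccc2)c1)c1ccc(OCc2ccccc2)cc1O | intermediate
4 | (2S)-7-(benzyloxy)-2-[3,4,5-tris(benzyloxy)phenyl]-2,3-dihydro-4H-chromen-4-one | O=C1C[C@@H](c2cc(OCc3ccccc3)c(OCc3ccccc3)c(OCc3ccccc3)c2)Oc2cc(OCc3ccccc3)ccc12 | intermediate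
5 | lithium (2S)-7-(benzyloxy)-2-[3,4,5-tris(benzyloxy)phenyl]-2H-chromen-4-olate | [Li]OC1=C[C@@H](c2cc(OCc3ccccc3)c(OCc3ccccc3)c(OCc3ccccc3)c2)Oc2cc(OCc3ccccc3)ccc12 | intermediate
6 | (2R,3R)-7-(benzyloxy)-3-hydroxy-2-[3,4,5-tris(benzyloxy)phenyl]-2,3-dihydro-4H-chromen-4-one (2,3-trans) | O=C1[C@H](O)[C@@H](c2cc(OCc3ccccc3)c(OCc3ccccc3)c(OCc3ccccc3)c2)Oc2cc(OCc3ccccc3)ccc12 | intermediate
7 | (2R,3R)-3,7-dihydroxy-2-(3,4,5-trihydroxyphenyl)-2,3-dihydro-4H-chromen-4-one, (+)-dihydrorobinetin | O=C1[C@H](O)[C@@H](c2cc(O)c(O)c(O)c2)Oc2cc(O)ccc12 | intermediate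
8 | (−)-epigallocatechin 3-O-gallate, (2R,3R) | O=C(O[C@@H]1Cc2c(O)cc(O)cc2O[C@@H]1c1cc(O)c(O)c(O)c1)c1cc(O)c(O)c(O)c1 | starting material
9 | (2R,3S,4R)-2-(3,4,5-trihydroxyphenyl)chromane-3,4,7-triol, (+)-leucorobinetinidin (2,3-trans-3,4-trans) | O[C@H]1[C@H](O)[C@@H](c2cc(O)c(O)c(O)c2)Oc2cc(O)ccc12 | intermediate
10 | (2R,3S)-3,7-dihydroxy-2-(3,4,5-trihydroxyphenyl)chroman-4-ylium (O-protonated A-ring p-quinone methide) | O[C@H]1[CH+]c2ccc(O)cc2O[C@@H]1c1cc(O)c(O)c(O)c1 | intermediate
11 | robinetinidol-(4α→8)-epigallocatechin 3-O-gallate; upper unit (2R,3S,4S), lower unit (2R,3R) | O=C(O[C@@H]1Cc2c(O)cc(O)c([C@@H]3c4ccc(O)cc4O[C@H](c4cc(O)c(O)c(O)c4)[C@H]3O)c2O[C@@H]1c1cc(O)c(O)c(O)c1)c1cc(O)c(O)c(O)c1 | target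

**Total step count:** 5. **Longest linear sequence:** 5 (1 or 2 → 3 → 4 → 6 → 7 → 11).

**Steps most likely to fail**

**Step 2.** The enone is unactivated and the closure is reversible. The flavanone:chalcone equilibrium is roughly 4:1, and retro-Michael opening erodes the ee, which may stall well below 90%.
- The fallback moves the stereocontrol from the ring closure to an epoxide. It sets out from 3 and comes back at 6, so steps 2 and 3 are both bypassed.
- Compound 3 is capped with MOMCl/iPr2NEt (CH2Cl2) to give the 2'-O-methoxymethyl chalcone F1.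
- Juliá–Colonna epoxidation (poly-L-leucine, urea–H2O2, DBU, THF) gives the (αR,βS)-trans-epoxy ketone F2.
- HCl in MeOH at 45 °C removes the MOM group. The freed phenol opens the epoxide 6-endo at the benzylic carbon with inversion, which gives (2R,3R)-6.

**Step 5.** Facial selectivity of the 5-deoxy 2,3-trans cation is only moderate. I estimate about 2–3:1 α:β. C6 attack and trimer formation compete, and the free phenols are hard to separate. I estimate 20–30% isolated yield of 11.
- The fallback is a protected, low-temperature Lewis-acid coupling. It sets out from 6 and 8 and comes back at 11.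
- Compound 6 is reduced (NaBH4, THF–EtOH) to tetra-O-benzylleucorobinetinidin F4.
- Compound 8 is perbenzylated (BnBr, K2CO3, DMF) to octa-O-benzyl-EGCG F5.
- TMSOTf in CH2Cl2 at −78 °C, with F5 in threefold excess, joins the two to the dodeca-O-benzyl dimer F6. Its isomers separate on ordinary silica gel.
- H2 over Pd(OH)2/C (THF–MeOH) then removes all twelve benzyl groups.

**Step 3.** The enolate can expel the phenoxide, which returns 3 and costs ee. It can also add to the sulfonimine by-product or be over-oxidised to the flavonol.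
- The fallback avoids any free enolate. It sets out from 4 and comes back at 6.
- Soft enolisation (TMSOTf, Et3N, CH2Cl2, 0 °C) gives the isolable (2S)-4-trimethylsilyloxy-2H-chromene F3.
- Rubottom oxidation with dimethyldioxirane (acetone–CH2Cl2, −40 °C) epoxidises the enol ether anti to the 2-aryl group.
- Aqueous citric acid work-up then releases trans-6.

**Further compounds**
F1 | step 2 | (E)-1-[4-(benzyloxy)-2-(methoxymethoxy)phenyl]-3-[3,4,5-tris(benzyloxy)phenyl]prop-2-en-1-one | O=C(/C=C/c1cc(OCc2ccccc2)c(OCc2ccccc2)c(OCc2ccccc2)c1)c1ccc(OCc2ccccc2)cc1OCOC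
F2 | step 2 | [4-(benzyloxy)-2-(methoxymethoxy)phenyl]{(2R,3S)-3-[3,4,5-tris(benzyloxy)phenyl]oxiran-2-yl}methanone | O=C([C@@H]1O[C@H]1c1cc(OCc2ccccc2)c(OCc2ccccc2)c(OCc2ccccc2)c1)c1ccc(OCc2ccccc2)cc1OCOC
F3 | step 3 | (2S)-7-(benzyloxy)-2-[3,4,5-tris(benzyloxy)phenyl]-4-(trimethylsilyloxy)-2H-chromene | C[Si](C)(C)OC1=C[C@@H](c2cc(OCc3ccccc3)c(OCc3ccccc3)c(OCc3ccccc3)c2)Oc2cc(OCc3ccccc3)ccc12
F4 | step 5 | (2R,3S,4R)-7-(benzyloxy)-2-[3,4,5-tris(benzyloxy)phenyl]chromane-3,4-diol | O[C@H]1[C@H](O)[C@@H](c2cc(OCc3ccccc3)c(OCc3ccccc3)c(OCc3ccccc3)c2)Oc2cc(OCc3ccccc3)ccc12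
F5 | step 5 | octa-O-benzyl-(−)-epigallocatechin 3-O-gallate | O=C(O[C@@H]1Cc2c(OCc3ccccc3)cc(OCc3ccccc3)cc2O[C@@H]1c1cc(OCc2ccccc2)c(OCc2ccccc2)c(OCc2ccccc2)c1)c1cc(OCc2ccccc2)c(OCc2ccccc2)c(OCc2ccccc2)c1
F6 | step 5 | dodeca-O-benzyl-robinetinidol-(4α→8)-epigallocatechin 3-O-gallate (free upper 3-OH) | O=C(O[C@@H]1Cc2c(OCc3ccccc3)cc(OCc3ccccc3)c([C@@H]3c4ccc(OCc5ccccc5)cc4O[C@H](c4cc(OCc5ccccc5)c(OCc5ccccc5)c(OCc5ccccc5)c4)[C@H]3O)c2O[C@@H]1c1cc(OCc2ccccc2)c(OCc2ccccc2)c(OCc2ccccc2)c1)c1cc(OCc2ccccc2)c(OCc2ccccc2)c(OCc2ccccc2)c1
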